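Numbering: C1 is the quaternary carbinol carbon, C7 its CH2O carbon, C2 (OH), C3 (OBz), C4=C5 and C6 (OBz) follow round the six-membered ring. Removing the oxygens at C2, C3 and C6 exposes a mirror plane through C7, C1 and C4: a prochiral cyclohexa-2,5-dienyl carbinol whose alkenes C2=C3 and C5=C6 are enantiotopic. A vanadium bis-hydroxamate catalyst anchored on the C7 hydroxyl epoxidises only C5=C6, on the C7 face; this one operation closes the oxirane, makes C1 stereogenic, sets C5 and C6 and leaves C2=C3 for a later directed dihydroxylation. The precursor is achiral [1-(triethylsilyloxy)cyclohexa-2,5-dien-1-yl]methanol: free primary alcohol to bind the metal, silylated tertiary oxygen that cannot direct.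

Key step: step 6

Convention: β is the face of the ring on which C7 stands at C1; α is the face of the C1 oxygen. In the target the oxygens at C1, C2 and C3 are α and the C6 oxygen is β.

Assumption: the sense of induction of the bis-hydroxamate catalyst on this substrate type has to be assigned by correlation. The two enantiomers of the ligand are equally accessible; the one that the correlation demands is taken.

Remark: the triethylsilyl group is put on the tertiary oxygen at the ester stage, before the primary hydroxyl exists, and the ester is reduced with iBu2AlH at low temperature, so that the silyl group cannot move to the primary oxygen. The C6 and C7 hydroxyls are benzoylated together after the epoxide has been transposed, which saves one step.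

Step 1
Reactants: 1 benzoic acid
Product: 2 cyclohexa-2,5-diene-1-carboxylic acid
Conditions: Na, NH3 (l), EtOH, −78 °C; then NH4Cl, cold aq. HCl
Reagents that add atoms: none
Why: Birch reduction, in which the carboxylate-stabilised anion is protonated at C1 and C4 to give the skipped 2,5-diene and no stereocentre.

Step 2
Reactants: 2 cyclohexa-2,5-diene-1-carboxylic acid
Product: 3 methyl cyclohexa-2,5-diene-1-carboxylate
Conditions: MeI, KHCO3, DMF, rt
Reagents that add atoms: iodomethane, CI
Why: SN2 O-alkylation of the carboxylate, with bicarbonate too weak a base to remove the doubly allylic C1 hydrogen, so the skipped diene should be neither isomerised nor C-methylated.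

Step 3
Reactants: 3 methyl cyclohexa-2,5-diene-1-carboxylate
Product: 5 methyl 1-hydroxycyclohexa-2,5-diene-1-carboxylate, via potassium ester enolate 4 (not isolated)
Conditions: KN(SiMe3)2, THF, −78 °C; then 2-(phenylsulfonyl)-3-phenyloxaziridine, −78 °C; aq. NH4Cl
Reagents that add atoms: 2-(phenylsulfonyl)-3-phenyloxaziridine, O=S(=O)(N1OC1c1ccccc1)c1ccccc1
Why: Enolate hydroxylation with an N-sulfonyloxaziridine (Davis oxidation), in which the cross-conjugated potassium dienolate should react at its central α-carbon as in Birch alkylations, and C1 is not yet stereogenic because its two vinyl arms are identical.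

Step 4
Reactants: 5 methyl 1-hydroxycyclohexa-2,5-diene-1-carboxylate; 6 triethylsilyl trifluoromethanesulfonate
Product: 7 methyl 1-(triethylsilyloxy)cyclohexa-2,5-diene-1-carboxylate
Conditions: 2,6-lutidine, CH2Cl2, −78 → 0 °C
Reagents that add atoms: triethylsilyl trifluoromethanesulfonate, CC[Si](CC)(CC)OS(=O)(=O)C(F)(F)F
Why: Silylation of a hindered tertiary alcohol with a silyl triflate and a hindered pyridine base, which keeps the medium non-acidic so that the doubly allylic carbinol cannot ionise and aromatise.

Step 5
Reactants: 7 methyl 1-(triethylsilyloxy)cyclohexa-2,5-diene-1-carboxylate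
Product: 9 [1-(triethylsilyloxy)cyclohexa-2,5-dien-1-yl]methanol, via silyloxy aldehyde 8 (not isolated)
Conditions: iBu2AlH (2.5 equiv), CH2Cl2, −78 → −20 °C; aq. KNaC4H4O6 (potassium sodium tartrate)
Reagents that add atoms: none
Why: Hydride reduction of the ester through the aldehyde, in which the covalent aluminium alkoxide formed at low temperature should not promote 1,4-silyl migration, so the silyl group stays on the tertiary oxygen and the primary hydroxyl is left free for the catalyst.

Step 6
Reactants: 9 [1-(triethylsilyloxy)cyclohexa-2,5-dien-1-yl]methanol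
Product: 10 [(1R,2S,6R)-2-(triethylsilyloxy)-7-oxabicyclo[4.1.0]hept-3-en-2-yl]methanol (C5–C6 β-epoxide)
Conditions: VO(OiPr)3 (2 mol%), trans-N,N′-dihydroxy-N,N′-bis(diphenylacetyl)cyclohexane-1,2-diamine (4 mol%, of the handedness that delivers 10), PhC(CH3)2OOH (1.1 equiv), toluene, 0 °C → rt
Reagents that add atoms: cumene hydroperoxide, CC(C)(OO)c1ccccc1
Why: Ligand exchange binds the C7 alkoxide and the cumyl peroxide to pentavalent vanadium held by the C2-symmetric bis-hydroxamate, and the peroxide oxygen is then passed intramolecularly to the π-bond of one ring alkene in a concerted transfer, which is the known vanadium and bis-hydroxamic acid asymmetric epoxidation of homoallylic alcohols used here as a desymmetrisation of a prochiral dienyl carbinol. The oxirane ring is closed by this concerted [2+1] oxygen-atom transfer, the C5–O and C6–O bonds forming on the same side of the alkene, not by an exo or endo displacement. C5 and C6 are set together on the β face because the two-atom tether C7–C1 can present the metal-bound peroxide only to the face of the ring that carries C7. C1 becomes stereogenic through the choice between the enantiotopic alkenes C5=C6 and C2=C3, and that choice is made by the chiral pocket of the ligand. The step needs group selectivity, face selectivity and mono-epoxidation: the ligand secures the first, the free primary C7 hydroxyl together with the silylated C1 oxygen (which cannot bind vanadium and so cannot direct to the α face) secures the second, and a small excess only of hydroperoxide secures the third. Any second epoxidation should consume the minor enantiomer preferentially, so over-oxidation would cost material but raise optical purity.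

Step 7
Reactants: 10 [(1R,2S,6R)-2-(triethylsilyloxy)-7-oxabicyclo[4.1.0]hept-3-en-2-yl]methanol
Product: 13 [6β-hydroxy-1α-(triethylsilyloxy)cyclohexa-2,4-dien-1-yl]methanol, via hydroxy selenide 11 (not isolated), via selenoxide 12 (not isolated)
Conditions: (PhSe)2, NaBH4, EtOH, rt → 60 °C; then THF, pyridine, 30% H2O2 (3 equiv), 0 °C → rt
Reagents that add atoms: none
Why: Epoxide-to-allylic-alcohol transposition by selenolate SN2 opening and selenoxide syn-elimination, in which the selenolate should attack C5, the oxirane carbon remote from the quaternary C1, with inversion, and the selenoxide should eliminate towards the allylic C4 hydrogen and away from the carbinol carbon, so that C6 keeps its β oxygen and C4=C5 is formed.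

Step 8
Reactants: 13 [6β-hydroxy-1α-(triethylsilyloxy)cyclohexa-2,4-dien-1-yl]methanol; 14 benzoyl chloride
Product: 15 [6β-(benzoyloxy)-1α-(triethylsilyloxy)cyclohexa-2,4-dien-1-yl]methyl benzoate
Conditions: BzCl (2.5 equiv), pyridine, DMAP (cat.), CH2Cl2, 0 °C → rt
Reagents that add atoms: benzoyl chloride, O=C(Cl)c1ccccc1
Why: Nucleophile-catalysed acylation (DMAP) of the primary C7 and the secondary C6 hydroxyl, with the tertiary oxygen masked and no stereocentre touched.

Step 9
Reactants: 15 [6β-(benzoyloxy)-1α-(triethylsilyloxy)cyclohexa-2,4-dien-1-yl]methyl benzoate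
Product: 16 [6β-(benzoyloxy)-1α-hydroxycyclohexa-2,4-dien-1-yl]methyl benzoate
Conditions: HF·pyridine, pyridine, THF, 0 °C → rt
Reagents that add atoms: none
Why: Fluoride-driven cleavage of the Si–O bond under pyridine-buffered conditions, which avoids both the base that would move benzoates and the acid that would dehydrate the dienol to an arene.

Step 10
Reactants: 16 [6β-(benzoyloxy)-1α-hydroxycyclohexa-2,4-dien-1-yl]methyl benzoate
Product: 18 [6β-(benzoyloxy)-1α,2α,3α-trihydroxycyclohex-4-en-1-yl]methyl benzoate, via osmate ester TMEDA chelate 17 (not isolated)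
Conditions: OsO4 (1.05 equiv), TMEDA (1.1 equiv), CH2Cl2, −78 °C; then conc. HCl, MeOH, rt
Reagents that add atoms: osmium tetroxide, O=[Os](=O)(=O)=O
Why: Hydrogen-bond-directed syn-dihydroxylation ([3+2] addition of the OsO4–TMEDA adduct), in which the only free hydroxyl, at C1, should steer the reagent to the neighbouring C2=C3 bond and to the α face, setting C2 and C3 with both oxygens cis to the C1 hydroxyl, while the C7 arm shields the β face and the allylic benzoate at C6 deactivates C4=C5.

Step 11
Reactants: 18 [6β-(benzoyloxy)-1α,2α,3α-trihydroxycyclohex-4-en-1-yl]methyl benzoate; 14 benzoyl chloride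
Product: 19 [(1R,2R,3R,6R)-3,6-bis(benzoyloxy)-1,2-dihydroxycyclohex-4-en-1-yl]methyl benzoate
Conditions: BzCl (1.1 equiv), pyridine, CH2Cl2, −40 → 0 °C
Reagents that add atoms: benzoyl chloride, O=C(Cl)c1ccccc1
Why: Kinetically site-selective esterification, since the allylic secondary C3 hydroxyl is the most accessible, the C2 hydroxyl is flanked by the quaternary C1 and by C3, and the tertiary C1 hydroxyl should not acylate under these conditions.

Compound list
1 | benzoic acid | OC(=O)c1ccccc1 | starting material
2 | cyclohexa-2,5-diene-1-carboxylic acid (1,4-dihydrobenzoic acid) | OC(=O)C1C=CCC=C1 | intermediate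
3 | methyl cyclohexa-2,5-diene-1-carboxylate | COC(=O)C1C=CCC=C1 | intermediate
4 | potassium enolate of 3, potassium (cyclohexa-2,5-dien-1-ylidene)(methoxy)methanolate | COC([O-])=C1C=CCC=C1.[K+] | intermediate (not isolated)
5 | methyl 1-hydroxycyclohexa-2,5-diene-1-carboxylate | COC(=O)C1(O)C=CCC=C1 | intermediate
6 | triethylsilyl trifluoromethanesulfonate | CC[Si](CC)(CC)OS(=O)(=O)C(F)(F)F | starting material
7 | methyl 1-(triethylsilyloxy)cyclohexa-2,5-diene-1-carboxylate | COC(=O)C1(O[Si](CC)(CC)CC)C=CCC=C1 | intermediate
8 | 1-(triethylsilyloxy)cyclohexa-2,5-diene-1-carbaldehyde | O=CC1(O[Si](CC)(CC)CC)C=CCC=C1 | intermediate (not isolated)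
9 | [1-(triethylsilyloxy)cyclohexa-2,5-dien-1-yl]methanol (achiral, mirror plane through C7, C1 and C4) | OCC1(O[Si](CC)(CC)CC)C=CCC=C1 | intermediate
10 | [(1R,2S,6R)-2-(triethylsilyloxy)-7-oxabicyclo[4.1.0]hept-3-en-2-yl]methanol; C5–C6 β-epoxide, oxirane cis to C7 and trans to the silyl ether | OC[C@@]1(O[Si](CC)(CC)CC)C=CC[C@H]2O[C@@H]12 | intermediate
11 | [6β-hydroxy-5α-(phenylselanyl)-1α-(triethylsilyloxy)cyclohex-2-en-1-yl]methanol | OC[C@@]1(O[Si](CC)(CC)CC)C=CC[C@H]([Se]c2ccccc2)[C@H]1O | intermediate (not isolated)
12 | selenoxide of 11 (both configurations at selenium) | OC[C@@]1(O[Si](CC)(CC)CC)C=CC[C@H]([Se](=O)c2ccccc2)[C@H]1O | intermediate (not isolated)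
13 | [6β-hydroxy-1α-(triethylsilyloxy)cyclohexa-2,4-dien-1-yl]methanol | OC[C@@]1(O[Si](CC)(CC)CC)C=CC=C[C@H]1O | intermediate
14 | benzoyl chloride | O=C(Cl)c1ccccc1 | starting material
15 | [6β-(benzoyloxy)-1α-(triethylsilyloxy)cyclohexa-2,4-dien-1-yl]methyl benzoate | O=C(OC[C@@]1(O[Si](CC)(CC)CC)C=CC=C[C@H]1OC(=O)c1ccccc1)c1ccccc1 | intermediate
16 | [6β-(benzoyloxy)-1α-hydroxycyclohexa-2,4-dien-1-yl]methyl benzoate | O=C(OC[C@@]1(O)C=CC=C[C@H]1OC(=O)c1ccccc1)c1ccccc1 | intermediate
17 | cyclic 2α,3α-osmate ester of 16 (dioxo glycolate of hexavalent osmium, chelated by TMEDA) | O=C(OC[C@@]1(O)[C@@H]2O[Os](=O)(=O)O[C@@H]2C=C[C@H]1OC(=O)c1ccccc1)c1ccccc1.CN(C)CCN(C)C | intermediate (not isolated)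
18 | [6β-(benzoyloxy)-1α,2α,3α-trihydroxycyclohex-4-en-1-yl]methyl benzoate | O=C(OC[C@@]1(O)[C@H](O)[C@H](O)C=C[C@H]1OC(=O)c1ccccc1)c1ccccc1 | intermediate
19 | [(1R,2R,3R,6R)-3,6-bis(benzoyloxy)-1,2-dihydroxycyclohex-4-en-1-yl]methyl benzoate (1α,2α-diol, 3α- and 6β-benzoates) | O=C(OC[C@@]1(O)[C@H](O)[C@H](OC(=O)c2ccccc2)C=C[C@H]1OC(=O)c1ccccc1)c1ccccc1 | target

Total steps: 11. Longest linear sequence: 11 steps (1 to 19).

Steps most likely to fail

Step 6. What may go wrong: weak discrimination between the two enantiotopic alkenes at the crowded quaternary centre, epoxidation of both alkenes, or hydrogen abstraction at the doubly allylic C4 by peroxide-derived radicals followed by fragmentation to an arene. The fallback replaces catalytic desymmetrisation by classical resolution; it sets out from 9 and comes back at 10. Hydroxyl-directed epoxidation of 9 with VO(acac)2 and t-BuOOH in CH2Cl2 at 0 °C should give the racemic β-epoxy alcohol F1, still cis to C7 because the same homoallylic hydroxyl delivers the oxygen. Steglich esterification (DCC, DMAP) with (R)-2-methoxy-2-phenylacetic acid should give the wanted diastereomeric ester F2 together with its diastereomer F3, to be separated by chromatography. Methanolysis of F2 (K2CO3, MeOH, 0 °C) should return 10 as a single enantiomer.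

Step 10. What may go wrong: delivery to the wrong alkene or the wrong face of the conjugated diene if the C1 hydroxyl is tied up in an internal hydrogen bond to a benzoate carbonyl, and dehydrative aromatisation of the dienol while it is handled. The fallback keeps the C4=C5 alkene latent as a sulfide until the diol is in place, so that the osmylation meets one alkene only and no dienol is formed; it sets out from 10 and comes back at 18. PhSNa (from PhSH and NaOH in EtOH) should open 10 at C5 to the trans hydroxy sulfide diol F4. BzCl, pyridine and DMAP should give the dibenzoate F5, and HF·pyridine should free the tertiary alcohol F6. OsO4–TMEDA, steered by the C1 hydroxyl to the α face of the only alkene, should give the osmate ester F7, to be cleaved with HCl in MeOH to the triol sulfide F8. mCPBA at −78 °C should give the sulfoxide F9, whose thermal syn-elimination (toluene, 110 °C, NaHCO3) towards C4 and away from the benzoyloxy-bearing C6 should form C4=C5 and give 18.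

Step 11. What may go wrong: loss of site selectivity, that is acylation at O2, double acylation, or acyl migration between O2 and O3. The fallback replaces amine-mediated kinetic acylation by tin-acetal activation; it sets out from 18 and comes back at 19. Bu2SnO in refluxing toluene with removal of water should convert the cis-2,3-diol into the dibutylstannylene acetal F10, which is treated with one equivalent of BzCl at 0 °C without added base. Acylation of such five-membered stannylenes is expected at the more accessible oxygen, here the allylic O3, and aqueous work-up should free the C2 hydroxyl to give 19.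

Further compounds
F1 | step 6 | racemic β-epoxy alcohol (10 and its enantiomer, 1:1) | OC[C@@]1(O[Si](CC)(CC)CC)C=CC[C@H]2O[C@@H]12.OC[C@]1(O[Si](CC)(CC)CC)C=CC[C@@H]2O[C@H]12
F2 | step 6 | (R)-2-methoxy-2-phenylacetate of 10 | CO[C@@H](C(=O)OC[C@@]1(O[Si](CC)(CC)CC)C=CC[C@H]2O[C@@H]12)c1ccccc1
F3 | step 6 | (R)-2-methoxy-2-phenylacetate of the enantiomer of 10 | CO[C@@H](C(=O)OC[C@]1(O[Si](CC)(CC)CC)C=CC[C@@H]2O[C@H]12)c1ccccc1
F4 | step 10 | [6β-hydroxy-5α-(phenylsulfanyl)-1α-(triethylsilyloxy)cyclohex-2-en-1-yl]methanol | OC[C@@]1(O[Si](CC)(CC)CC)C=CC[C@H](Sc2ccccc2)[C@H]1O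
F5 | step 10 | [6β-(benzoyloxy)-5α-(phenylsulfanyl)-1α-(triethylsilyloxy)cyclohex-2-en-1-yl]methyl benzoate | O=C(OC[C@@]1(O[Si](CC)(CC)CC)C=CC[C@H](Sc2ccccc2)[C@H]1OC(=O)c1ccccc1)c1ccccc1
F6 | step 10 | [6β-(benzoyloxy)-1α-hydroxy-5α-(phenylsulfanyl)cyclohex-2-en-1-yl]methyl benzoate | O=C(OC[C@@]1(O)C=CC[C@H](Sc2ccccc2)[C@H]1OC(=O)c1ccccc1)c1ccccc1
F7 | step 10 | cyclic 2α,3α-osmate ester of F6, chelated by TMEDA | O=C(OC[C@@]1(O)[C@@H]2O[Os](=O)(=O)O[C@@H]2C[C@H](Sc2ccccc2)[C@H]1OC(=O)c1ccccc1)c1ccccc1.CN(C)CCN(C)C
F8 | step 10 | [6β-(benzoyloxy)-1α,2α,3α-trihydroxy-5α-(phenylsulfanyl)cyclohexyl]methyl benzoate | O=C(OC[C@@]1(O)[C@H](O)[C@H](O)C[C@H](Sc2ccccc2)[C@H]1OC(=O)c1ccccc1)c1ccccc1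
F9 | step 10 | sulfoxide of F8 (both configurations at sulfur) | O=C(OC[C@@]1(O)[C@H](O)[C@H](O)C[C@H](S(=O)c2ccccc2)[C@H]1OC(=O)c1ccccc1)c1ccccc1
F10 | step 11 | 2α,3α-O-dibutylstannylene acetal of 18 | O=C(OC[C@@]1(O)[C@@H]2O[Sn](CCCC)(CCCC)O[C@@H]2C=C[C@H]1OC(=O)c1ccccc1)c1ccccc1
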